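**Target:** (13S)-8α-acetoxylabdan-15-oic acid (5S,8R,9R,10S,13S), the 8-O-acetate of labdanolic acid.

**Retrosynthetic overview**
1. Target 12 ⇐ hydrogenation of the (11E)-alkene acid 11.
2. 11 ⇐ Ireland–Claisen [3,3] rearrangement of diacetate 8, which forms C13–C14, relays the C11 configuration to C13, and carries the C8 acetate through unchanged.
3. 8 ⇐ (Z)-allylic diol 6 ⇐ Wittig olefination of lactol 4 ⇐ 11α-hydroxysclareolide 3 ⇐ (+)-sclareolide 1.
4. Rings: ring A and ring B (C5, C8, C9, C10) are bought intact in 1; no carbocycle is formed, and the lactone ring is opened in the Wittig step.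

Assumption: labdane numbering is used throughout, and the enolate of 1 is taken to be hydroxylated on its α face (anti to the C8 and C10 methyl groups). This is based on steric reasoning, not on a recalled precedent.

**Route**

Step 1
Reactants: 1 (+)-sclareolide
Product: 3 (11S)-11α-hydroxysclareolide, via potassium enolate of sclareolide 2 (not isolated)
Conditions: KN(SiMe3)2, THF, −78 °C; then (±)-2-(phenylsulfonyl)-3-phenyloxaziridine, −78 °C; aq. NH4Cl
Reagents that add atoms: 2-(phenylsulfonyl)-3-phenyloxaziridine, O=S(=O)(c1ccccc1)N1OC1c1ccccc1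
Why: Enolate hydroxylation with an N-sulfonyloxaziridine (Davis oxidation), in which the β face of the C11 enolate is shielded by the axial C8 and C10 methyl groups, so oxygen should arrive from the α face and C11 is set by the ring stereocentres.

Step 2
Reactants: 3 (11S)-11α-hydroxysclareolide
Product: 4 (11S)-11α-hydroxysclareolide lactol (anomer mixture at C12)
Conditions: i-Bu2AlH (2.5 equiv), CH2Cl2, −78 °C; aq. KNaC4H4O6
Reagents that add atoms: none
Why: Partial lactone reduction with i-Bu2AlH stops at the aluminium hemiacetal at −78 °C, so the lactol forms without touching C11.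

Step 3
Reactants: 4 (11S)-11α-hydroxysclareolide lactol
Product: 6 (11R,12Z)-14,15-dinorlabd-12-ene-8α,11-diol, via open-chain hydroxy aldehyde 5 (not isolated)
Conditions: EtPPh3Br (4 equiv), KN(SiMe3)2 (3.9 equiv), THF, 0 °C; then 4, −78 °C → rt
Reagents that add atoms: ethyltriphenylphosphonium bromide, CC[P+](c1ccccc1)(c1ccccc1)c1ccccc1.[Br-]
Why: Wittig olefination of the ring-opened lactol with a salt-free unstabilised ylide gives the (Z)-alkene through the kinetic cis-oxaphosphetane, and the α-alkoxide formed first suppresses enolisation so C11 is retained.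

Step 4
Reactants: 6 (11R,12Z)-14,15-dinorlabd-12-ene-8α,11-diol
Product: 8 (11R,12Z)-14,15-dinorlabd-12-ene-8α,11-diyl diacetate, via 11-monoacetate 7 (not isolated)
Conditions: AcCl, PhNMe2, CH2Cl2, 0 °C → rt
Reagents that add atoms: acetyl chloride, CC(=O)Cl
Why: Acylation with acetyl chloride and N,N-dimethylaniline is forcing enough to esterify the hindered tertiary 8α-OH (as it does in sclareol) as well as the secondary allylic alcohol, and no stereocentre is touched.

Step 5
Reactants: 8 (11R,12Z)-14,15-dinorlabd-12-ene-8α,11-diyl diacetate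
Product: 11 (11E,13R)-8α-acetoxylabd-11-en-15-oic acid, via bis(trimethylsilyl ketene acetal) 9 (not isolated), via rearranged bis-silyl ester 10 (not isolated)
Conditions: LiN(i-Pr)2 (3 equiv), Me3SiCl/Et3N, THF, −78 °C; warm to 60 °C; then 1 M HCl
Reagents that add atoms: none
Why: Ireland–Claisen rearrangement, a [3,3]-sigmatropic shift through a chair in which the decalin on C11 sits equatorial (axial would clash with the cis methyl of the Z alkene), so C13–C14 forms on the face the C11–O bond leaves and the C11 configuration is relayed to C13, while the C8 ketene acetal has no allyl partner and reverts to the acetate on acidic work-up.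

Step 6
Reactants: 11 (11E,13R)-8α-acetoxylabd-11-en-15-oic acid
Product: 12 (13S)-8α-acetoxylabdan-15-oic acid
Conditions: H2 (1 atm), PtO2, EtOAc, rt
Reagents that add atoms: none
Why: Catalytic hydrogenation of the disubstituted alkene over platinum, which causes little double-bond migration, so the allylic C13 centre is not scrambled and the tertiary acetate and the acid are untouched.

**Compound list**

1 | (+)-sclareolide (8α,12-lactone of 8α-hydroxy-13,14,15,16-tetranorlabdan-12-oic acid; 5S,8R,9R,10S) | O=C1O[C@]2(C)CC[C@H]3C(C)(C)CCC[C@]3(C)[C@H]2C1 | starting material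
2 | potassium enolate of sclareolide (C11=C12 enolate) | [K+].[O-]C=1O[C@]2(C)CC[C@H]3C(C)(C)CCC[C@]3(C)[C@H]2C=1 | intermediate
3 | (11S)-11α-hydroxysclareolide (OH anti to the C8 and C10 methyl groups) | O=C1O[C@]2(C)CC[C@H]3C(C)(C)CCC[C@]3(C)[C@H]2[C@@H]1O | intermediate
4 | (11S)-11α-hydroxysclareolide lactol (8α,12-epoxy-13,14,15,16-tetranorlabdane-11α,12-diol, anomer mixture) | OC1O[C@]2(C)CC[C@H]3C(C)(C)CCC[C@]3(C)[C@H]2[C@@H]1O | intermediate
5 | (11S)-8α,11-dihydroxy-13,14,15,16-tetranorlabdan-12-al (ring-opened form of 4, present as its alkoxide) | O[C@]1(C)CC[C@H]2C(C)(C)CCC[C@]2(C)[C@H]1[C@H](O)C=O | intermediate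
6 | (11R,12Z)-14,15-dinorlabd-12-ene-8α,11-diol (decalin-8α-ol bearing a (1R,2Z)-1-hydroxybut-2-enyl chain on C9) | O[C@]1(C)CC[C@H]2C(C)(C)CCC[C@]2(C)[C@H]1[C@H](O)/C=C\C | intermediate
7 | (11R,12Z)-11-acetoxy-14,15-dinorlabd-12-en-8α-ol | O[C@]1(C)CC[C@H]2C(C)(C)CCC[C@]2(C)[C@H]1[C@H](OC(C)=O)/C=C\C | intermediate
8 | (11R,12Z)-14,15-dinorlabd-12-ene-8α,11-diyl diacetate | CC(=O)O[C@]1(C)CC[C@H]2C(C)(C)CCC[C@]2(C)[C@H]1[C@H](OC(C)=O)/C=C\C | intermediate
9 | bis(trimethylsilyl ketene acetal) of 8 (both acetates as 1-(trimethylsilyloxy)vinyl ethers) | C=C(O[Si](C)(C)C)O[C@]1(C)CC[C@H]2C(C)(C)CCC[C@]2(C)[C@H]1[C@H](OC(=C)O[Si](C)(C)C)/C=C\C | intermediate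
10 | trimethylsilyl (11E,13R)-8α-[1-(trimethylsilyloxy)vinyloxy]labd-11-en-15-oate | C=C(O[Si](C)(C)C)O[C@]1(C)CC[C@H]2C(C)(C)CCC[C@]2(C)[C@H]1/C=C/[C@H](C)CC(=O)O[Si](C)(C)C | intermediate
11 | (11E,13R)-8α-acetoxylabd-11-en-15-oic acid (13R here is the same spatial arrangement as 13S in 12; only the CIP priorities change on hydrogenation) | CC(=O)O[C@]1(C)CC[C@H]2C(C)(C)CCC[C@]2(C)[C@H]1/C=C/[C@H](C)CC(=O)O | intermediate
12 | (13S)-8α-acetoxylabdan-15-oic acid | CC(=O)O[C@]1(C)CC[C@H]2C(C)(C)CCC[C@]2(C)[C@H]1CC[C@H](C)CC(=O)O | target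

**Step count:** 6 steps in total; longest linear sequence 6 steps (from 1).

**Steps most likely to fail**

Step 3 (Wittig on the unprotected dihydroxy lactol). The risks are erosion of Z selectivity, which translates directly into the C13 epimer after step 5, and epimerisation at C11 through the α-hydroxy aldehyde. The fallback sets out from 3 and comes back at 6. The secondary alcohol of 3 is silylated with t-BuMe2SiOTf and 2,6-lutidine to give (11S)-11α-(tert-butyldimethylsilyloxy)sclareolide F3. Reduction with i-Bu2AlH gives the silyloxy lactol F4. The same ethylidene Wittig reaction, now on a neutral α-silyloxy aldehyde, gives the (11R,12Z)-11-silyloxy alkene F5. Bu4NF in THF then removes the silyl group to return diol 6.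

Step 5 (Ireland–Claisen with two acetates enolised at once). The risks are Claisen-type condensation, C-silylation and loss of the tertiary acetate. The fallback sets out from 6 and comes back at 11. Only the secondary alcohol is acetylated (Ac2O, pyridine) and monoacetate 7 is isolated. Treatment with LiN(i-Pr)2 and Me3SiCl silylates the tertiary alkoxide and gives the mono ketene acetal, the (11R,12Z)-8α-trimethylsilyloxy 11-[1-(trimethylsilyloxy)vinyl] ether F6. This rearranges on warming to trimethylsilyl (11E,13R)-8α-trimethylsilyloxylabd-11-en-15-oate F7. Acidic work-up gives (11E,13R)-8α-hydroxylabd-11-en-15-oic acid F8. AcCl and PhNMe2 then acetylate the tertiary alcohol and form the mixed acetic anhydride of 11, F9, which aqueous NaHCO3 hydrolyses to 11.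

Step 1 (enolate hydroxylation). The risks are addition of the enolate to the sulfonimine by-product, over-oxidation, and incomplete facial selectivity at C11. The fallback sets out from 1 and comes back at 3. The lithium enolate of 1 (LiN(i-Pr)2, THF, −78 °C) is trapped with Me3SiCl and the trimethylsilyl ketene acetal of sclareolide F1 is isolated. Rubottom oxidation with mCPBA (NaHCO3, hexane/CH2Cl2, −15 °C) epoxidises its α face and, after silyl migration, gives (11S)-11α-(trimethylsilyloxy)sclareolide F2. Citric acid in MeOH removes the silyl group to give 3. The C11 configuration should be confirmed at 3 by NOE between H-11 and the C8 and C10 methyl groups.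

**Further compounds**

F1 | step 1 | trimethylsilyl ketene acetal of sclareolide (12-trimethylsilyloxy-8α,12-epoxy-13,14,15,16-tetranorlabd-11-ene) | C[Si](C)(C)OC=1O[C@]2(C)CC[C@H]3C(C)(C)CCC[C@]3(C)[C@H]2C=1
F2 | step 1 | (11S)-11α-(trimethylsilyloxy)sclareolide | O=C1O[C@]2(C)CC[C@H]3C(C)(C)CCC[C@]3(C)[C@H]2[C@@H]1O[Si](C)(C)C
F3 | step 3 | (11S)-11α-(tert-butyldimethylsilyloxy)sclareolide | O=C1O[C@]2(C)CC[C@H]3C(C)(C)CCC[C@]3(C)[C@H]2[C@@H]1O[Si](C)(C)C(C)(C)C
F4 | step 3 | (11S)-11α-(tert-butyldimethylsilyloxy)sclareolide lactol (anomer mixture) | OC1O[C@]2(C)CC[C@H]3C(C)(C)CCC[C@]3(C)[C@H]2[C@@H]1O[Si](C)(C)C(C)(C)C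
F5 | step 3 | (11R,12Z)-11-(tert-butyldimethylsilyloxy)-14,15-dinorlabd-12-en-8α-ol | O[C@]1(C)CC[C@H]2C(C)(C)CCC[C@]2(C)[C@H]1[C@H](O[Si](C)(C)C(C)(C)C)/C=C\C
F6 | step 5 | (11R,12Z)-8α-trimethylsilyloxy-11-[1-(trimethylsilyloxy)vinyloxy]-14,15-dinorlabd-12-ene | C[Si](C)(C)O[C@]1(C)CC[C@H]2C(C)(C)CCC[C@]2(C)[C@H]1[C@H](OC(=C)O[Si](C)(C)C)/C=C\C
F7 | step 5 | trimethylsilyl (11E,13R)-8α-trimethylsilyloxylabd-11-en-15-oate | C[Si](C)(C)O[C@]1(C)CC[C@H]2C(C)(C)CCC[C@]2(C)[C@H]1/C=C/[C@H](C)CC(=O)O[Si](C)(C)C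
F8 | step 5 | (11E,13R)-8α-hydroxylabd-11-en-15-oic acid | O[C@]1(C)CC[C@H]2C(C)(C)CCC[C@]2(C)[C@H]1/C=C/[C@H](C)CC(=O)O
F9 | step 5 | mixed acetic anhydride of (11E,13R)-8α-acetoxylabd-11-en-15-oic acid | CC(=O)O[C@]1(C)CC[C@H]2C(C)(C)CCC[C@]2(C)[C@H]1/C=C/[C@H](C)CC(=O)OC(C)=O
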